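The time here was 15 h: the run of a closed flask in delta, the average stay in a tank in alpha.

| setting | delta | alpha |
|---|---|---|
| Z | 1.3 M | 1.3 M |
| time | 15 h |  |
| remark | everything together in a closed stirred flask, run for 15 h | a single well-mixed tank run continuously and read at steady state, 15 h in it on average |

    E ⇌ D (K1 = 0.62, k1 = 0.39 h⁻¹)
    Z → E (k2 = 2.5 × 10⁻⁴ h⁻¹)
    Z + 2 E → 3 E (k3 = 0.32 M⁻² h⁻¹)
    Z + E → Z.E (k4 = 0.063 M⁻¹ h⁻¹)

* the set-up with the highest share of E in all that became E or Z.E or D, at the outlet or at the end ("none" if the first two lie within 2 percentage points) (delta / alpha / none)
* share of E in all that became E or Z.E or D, at the outlet or at the end, delta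
* share of E in all that became E or Z.E or D, at the outlet or at the end, alpha

- in percentages every species weighs as the Z in it: one Z.E counts as two
- a doubled species enters its step squared and goes two at a time
- the stated concentrations are those of everything mixed, before any reaction; amounts are the same in each set-up
- run time (delta): 15 h

I drew the curve of the pool [E]+[D] in delta. It started with slope 3.25 × 10⁻⁴ M h⁻¹, the feed from Z, and [Z] stayed near its charge. The relaxation time of E ⇌ D, about 0.981 h, is far shorter than the run, and it gives a knee in E's share of the pool, not in the pool itself; I took that share as its equilibrium value, 61.7%. Capture of E by Z is then pseudo-first-order, so I carried the pool's drain constant λ, the capture constant at charged [Z] times E's share of the pool, 0.0506 h⁻¹. The pool bends towards the level feed/λ, 0.00643 M, as one minus exp(−λt), and in delta stood at 0.00342 M after 15 h. There the autocatalytic step ran at 1.07% of capture, so I dropped it.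

Whatever was fed but is not in the pool is Z.E, counted double, so the share of E is E's part of the pool over twice the total fed minus the pool. That gave 33.3% for delta. In alpha the tank balance gives a pool of feed·τ/(one plus λτ), 0.00277 M, smaller than in delta, and a share of 24.5%.

The forecast said 33% for delta and 25% for alpha, slightly above my alpha, and chose delta: “The tank's broad residence-time spread gives the double-weighted Z.E more weight relative to E than the batch does”.

The simulation gave 33.3% for delta and 25.0% for alpha, so delta led. For E, the half-life by the first step alone, forward rate only with the way back not counted, is 1.8 h, shorter than the 8.5 h by the fourth step alone with the other concentrations as charged in delta, and short against 15 h. With the same λ, delta at 150 h has a pool of 0.00643 M and a reckoned share of 4.35%; the flask left that long gave 4.53%.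

All constants belong to no real substance, and the outcome is calculated.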